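Set side by side, zeta and gamma differ in their charges, c(X) exceeding c(L) in zeta and falling short of it in gamma, yet they answer one question alike.

| flask | L | X | temperature | remark | time |
|---|---|---|---|---|---|
| zeta | 0.17 M | 0.275 M | −40 °C | run made earlier |  |
| delta | 0.38 M | 0.275 M | 2 °C | run made earlier |  |
| gamma | 0.25 M | 0.14 M | −40 °C | run made earlier |  |
| cedar | 0.25 M | 0.275 M | −10 °C |  | 20 d |
| maple | 0.25 M | 0.275 M | 15 °C |  | 20 d |
| ash | 0.25 M | 0.275 M | −35 °C |  | 20 d |
| larch | 0.25 M | 0.275 M | 40 °C |  | 20 d |

| run | time / d | E / % | L / % |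
|---|---|---|---|
| zeta | 8.00 | 20 | 82 |
| zeta | 12.0 | 29 | 71 |
| zeta | 20.0 | 39 | 57 |
| zeta | 25.0 | 49 | 49 |
| zeta | 40.0 | 57 | 37 |
| zeta | 50.0 | 64 | 31 |
| delta | 0.625 | 47 | 48 |
| delta | 0.833 | 47 | 40 |
| delta | 1.04 | 49 | 41 |
| delta | 1.67 | 54 | 33 |
| delta | 3.00 | 58 | 34 |
| delta | 4.00 | 59 | 33 |
| delta | 6.00 | 58 | 28 |
| gamma | 5.00 | 9 | 89 |
| gamma | 8.00 | 11 | 88 |
| gamma | 12.0 | 16 | 86 |
| gamma | 25.0 | 26 | 74 |
| gamma | 50.0 | 37 | 60 |

(readings scatter by 1.5 percentage points)

- which flask leads in amount of E, in percent of the L charged ("all alike" within 1.5 percentage points) (cedar / maple / ash / larch / all alike)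
- how much E is there at the end, in percent of the L charged: cedar
- how much E is there at the end, in percent of the L charged: maple
- how much E is there at the end, in percent of the L charged: ash
- how much E is there at the end, in percent of the L charged: larch

- the numbers in the tables scatter with a standard deviation of 1.5 percentage points
- a reading of L is of its free form alone

*Which question?* Follow one molecule of L. Once it has left the free form, what are its chances of standing as E?

*Read it off.* The last reading of zeta gives 92.8%. That is E divided by the L that has gone, both in percent of the L charged, and I call it the arrival share; the trade's term is selectivity. The last reading of gamma gives 92.5%.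

*Is it a constant?* Not from run to run. Delta, at 2 °C, pooled over its 7 readings as summed E over summed L gone, gives 84.0%. Its single readings run from 78.3% at 0.833 d to 90.4% at 0.625 d, each a ratio of two scattered readings, and they show no course in time that I can read, so I use the pooled figure.

*So what do you commit to?* Cedar stands between the cold runs and delta in temperature, so I take its share between 84.0% and 92.8%. I assume that nearly all its L goes in 20 d, which puts E for cedar in that same band. Ash is close to zeta in temperature, and zeta had lost 43.0% of its L at 20.0 d, so I expect ash to keep the cold share on a smaller conversion. Maple and larch are warmer than delta, so I put their shares below 84.0%. Cedar leads.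

The forecast also names cedar, giving 79% for cedar, 61% for maple, 52% for ash and 39% for larch, with the stall in delta read as “so the reaction is reversible”; its cedar figure lies below my band.

The flasks give 84.4% for cedar, 44.0% for maple, 51.9% for ash and 4.81% for larch, so cedar leads. The shares of maple and larch are 59.9% and 8.40%.

    L → Q (k = 3.10 × 10⁻⁵ h⁻¹, Ea = 130 kJ mol⁻¹)
    L + X ⇌ E (K = 3.90 M⁻¹, k = 5.80 M⁻¹ h⁻¹, Ea = 54.0 kJ mol⁻¹, ΔH = −68.0 kJ mol⁻¹)
    X + E → Z (k = 0.150 M⁻¹ h⁻¹, Ea = 74.0 kJ mol⁻¹)
    L + X ⇌ G (K = 8.00 M⁻¹, k = 3.00 M⁻¹ h⁻¹, Ea = 70.0 kJ mol⁻¹, ΔH = −3.00 kJ mol⁻¹)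
    (constants at 40 °C)

Cedar holds 6.94% of free L at 20.0 d, so the arrival share 92.8% applied to the L gone gives 86.4% of E, against the 84.4% found. The neighbour is cedar with 0.11 M of X. There X is the limiting reagent, and its charge lets 44.0% of the L go. The same share turns that into 40.8% of E. At 20.0 d that neighbour holds 39.7% of E, with 1.77% of its X left.

The earlier runs and the new flask stem from a simulated flask from invented constants, noise included.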